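**Strategy.** Everything rests on disconnecting the C2–C3 bond of ring C. The precursor is an open-chain 2-diazoacetyl aryl ether: ring A carries a diazomethyl ketone (future C4 and C3) next to a 4-methoxybenzyl ether (future O1, C2 and ring B). A chiral dirhodium tetracarboxylate turns the diazo carbon into a carbene that inserts into a C–H bond of the 1,6-related OCH2 group, a methylene that is benzylic to ring B and alpha to O1. One operation closes ring C, forms its only new C–C bond and sets the single stereocentre C2, under neutral conditions in which the flavanone cannot racemise by retro-oxa-Michael ring opening.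

Key step: step 5

Assumption: the route is written for whichever hand of Rh2(BSP)4 delivers the 2S enantiomer; no reliable model fixes the sense of induction for this acceptor carbene, and one calibration run settles the choice between the mirror-image catalysts (from D- or L-proline).

Step 1
Reactants: 1 1,2,3,4-tetramethoxybenzene
Product: 4 2,3,4,5-tetramethoxyphenol, via aryllithium 2 (not isolated), via dimethyl arylboronate 3 (not isolated)
Conditions: n-BuLi, TMEDA, THF, 0 °C; B(OMe)3, −78 °C to rt; AcOH, 30% aq H2O2, 0 °C to rt
Reagents that add atoms: hydrogen peroxide, OO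
Why: Directed ortho-lithiation beside a methoxy group (the two ring hydrogens of 1 are equivalent, so one aryllithium results), borylation and peroxide oxidation with 1,2-migration of the aryl group from boron to oxygen should give the phenol.

Step 2
Reactants: 4 2,3,4,5-tetramethoxyphenol
Product: 7 1-(2-hydroxy-3,4,5,6-tetramethoxyphenyl)ethanone, via aryl acetate 5 (not isolated), via difluoroboron chelate 6 (not isolated)
Conditions: AcOH, BF3·OEt2, 90 °C; then EtOH–H2O, reflux
Reagents that add atoms: acetic acid, CC(=O)O
Why: BF3-promoted esterification and Fries rearrangement (Friedel–Crafts C-acylation) can reach only the single free ring position, which is ortho to the hydroxyl, and the ketone is held as its BF2 chelate until aqueous ethanol releases it.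

Step 3
Reactants: 7 1-(2-hydroxy-3,4,5,6-tetramethoxyphenyl)ethanone, 8 4-methoxybenzyl chloride
Product: 9 1-[3,4,5,6-tetramethoxy-2-[(4-methoxyphenyl)methoxy]phenyl]ethanone
Conditions: K2CO3, DMF, 60 °C
Reagents that add atoms: none
Why: Williamson ether synthesis, in which the phenoxide is the only nucleophile of consequence (ring A has no free carbon for C-alkylation and K2CO3 does not enolise the ketone) and the benzylic chloride is a reactive SN2 partner.

Step 4
Reactants: 9 1-[3,4,5,6-tetramethoxy-2-[(4-methoxyphenyl)methoxy]phenyl]ethanone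
Product: 12 2-diazo-1-[3,4,5,6-tetramethoxy-2-[(4-methoxyphenyl)methoxy]phenyl]ethanone, via lithium enolate 10 (not isolated), via trifluoroacetyl ketone 11 (not isolated)
Conditions: LiN(SiMe3)2, THF, −78 °C; CF3CO2CH2CF3, −78 °C; dilute aq HCl work-up, crude; then MsN3, Et3N, H2O (1 equiv), MeCN, rt
Reagents that add atoms: methanesulfonyl azide, CS(=O)(=O)N=[N+]=[N-]
Why: Detrifluoroacetylative diazo transfer, in which Claisen-type C-trifluoroacetylation of the kinetic methyl ketone enolate gives an activated 1,3-diketone that accepts the diazo group from the sulfonyl azide and loses the trifluoroacetyl group as the N-acyl sulfonamide, under conditions that leave the aryl ethers untouched.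

Step 5
Reactants: 12 2-diazo-1-[3,4,5,6-tetramethoxy-2-[(4-methoxyphenyl)methoxy]phenyl]ethanone
Product: 14 (2S)-5,6,7,8-tetramethoxy-2-(4-methoxyphenyl)-2,3-dihydro-4H-chromen-4-one [(2S)-5,6,7,8,4'-pentamethoxyflavanone], via dirhodium carbene 13 (not isolated)
Conditions: Rh2(BSP)4 (dirhodium tetrakis[N-(benzenesulfonyl)prolinate], 2 mol%, one antipode, selected for the 2S flavanone), CH2Cl2, 0 °C to rt, slow addition of 12
Reagents that add atoms: none
Why: The dirhodium tetracarboxylate takes N2 from 12 to give the electrophilic acceptor carbene 13, whose carbene carbon (future C3) inserts into one C–H bond of the ArO–CH2–Ar' methylene (future C2) through a concerted but asynchronous three-centre transition state with hydride-transfer character, which forms the C2–C3 bond with retention at C2 and releases the catalyst. The closest known reaction type is the intramolecular C–H insertion of divalent-rhodium carbenes derived from 2-alkoxyaryl diazo ketones, which gives chroman-4-ones, together with carbene insertion into benzylic ether C–H bonds. Ring C closes as a six-membered ring by 1,6-C–H insertion; the usually preferred 1,5-position is the hydrogen-free atom O1, so no smaller carbocycle can form. The only stereocentre, C2, is set by the chiral N-sulfonylprolinate ligand sphere of the catalyst, which selects one of the two enantiotopic benzylic hydrogens for replacement. The step needs site selectivity over the equally distant methyl C–H bonds of the methoxy group on the other side of the ketone (future C5-OMe) and chemoselectivity over attack of the carbene on the O1 lone pair (oxonium ylide, then 1,2-shift of the benzyl group): the first is secured because the chosen C–H is secondary, benzylic, alpha to oxygen and para-methoxy-activated, hence by far the best hydride donor, and the second is favoured by the weakly basic, doubly ortho-flanked aryl ether oxygen and by a carboxylate catalyst of moderate electrophilicity at low temperature. The product forms under neutral conditions, so C2 is not scrambled by retro-oxa-Michael opening.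

**Compound list**

1 | 1,2,3,4-tetramethoxybenzene | COc1ccc(OC)c(OC)c1OC | starting material
2 | (2,3,4,5-tetramethoxyphenyl)lithium | [Li]c1cc(OC)c(OC)c(OC)c1OC | intermediate
3 | dimethyl (2,3,4,5-tetramethoxyphenyl)boronate | COB(OC)c1cc(OC)c(OC)c(OC)c1OC | intermediate
4 | 2,3,4,5-tetramethoxyphenol | COc1cc(O)c(OC)c(OC)c1OC | intermediate
5 | 2,3,4,5-tetramethoxyphenyl acetate | CC(=O)Oc1cc(OC)c(OC)c(OC)c1OC | intermediate
6 | difluoroboron chelate of 7 (BF2 bridging the phenolic and the ketone oxygen) | CC1=[O+][B-](F)(F)Oc2c(OC)c(OC)c(OC)c(OC)c12 | intermediate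
7 | 1-(2-hydroxy-3,4,5,6-tetramethoxyphenyl)ethanone | CC(=O)c1c(O)c(OC)c(OC)c(OC)c1OC | intermediate
8 | 4-methoxybenzyl chloride | COc1ccc(CCl)cc1 | starting material
9 | 1-[3,4,5,6-tetramethoxy-2-[(4-methoxyphenyl)methoxy]phenyl]ethanone | COc1ccc(COc2c(OC)c(OC)c(OC)c(OC)c2C(C)=O)cc1 | intermediate
10 | lithium enolate of 9 | COc1ccc(COc2c(OC)c(OC)c(OC)c(OC)c2C(=C)O[Li])cc1 | intermediate
11 | 4,4,4-trifluoro-1-[3,4,5,6-tetramethoxy-2-[(4-methoxyphenyl)methoxy]phenyl]butane-1,3-dione | COc1ccc(COc2c(OC)c(OC)c(OC)c(OC)c2C(=O)CC(=O)C(F)(F)F)cc1 | intermediate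
12 | 2-diazo-1-[3,4,5,6-tetramethoxy-2-[(4-methoxyphenyl)methoxy]phenyl]ethanone | COc1ccc(COc2c(OC)c(OC)c(OC)c(OC)c2C(=O)C=[N+]=[N-])cc1 | intermediate
13 | dirhodium carbene from 12 on Rh2(BSP)4 (carbene on the axial site of one rhodium; paddlewheel written with formal charges; the structure does not show the hand of the catalyst) | COc1ccc(COc2c(OC)c(OC)c(OC)c(OC)c2C(=O)C=[Rh-2]3456OC(C7CCCN7S(=O)(=O)c7ccccc7)=[O+][Rh-2]3(OC(C7CCCN7S(=O)(=O)c7ccccc7)=[O+]4)([O+]=C(C7CCCN7S(=O)(=O)c7ccccc7)O5)OC(C7CCCN7S(=O)(=O)c7ccccc7)=[O+]6)cc1 | intermediate
14 | (2S)-5,6,7,8-tetramethoxy-2-(4-methoxyphenyl)-2,3-dihydro-4H-chromen-4-one | COc1ccc([C@@H]2CC(=O)c3c(OC)c(OC)c(OC)c(OC)c3O2)cc1 | target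

**Total step count:** 5. **Longest linear sequence:** 5 steps (1 to 14).

**Steps most likely to fail**

1. Step 5. The carbene may be captured by the lone pair of the benzylic ether oxygen and then suffer 1,2-shift of the 4-methoxybenzyl group with ring contraction instead of inserting into C–H. An acceptor-only carbene may also discriminate poorly between the two enantiotopic benzylic hydrogens. The fallback sets out from 7 and returns at 14; it makes the C2–aryl bond in place of the C2–C3 bond. Condensation of 7 with N,N-dimethylformamide dimethyl acetal (toluene, 100 °C) should give (E)-3-(dimethylamino)-1-(2-hydroxy-3,4,5,6-tetramethoxyphenyl)prop-2-en-1-one F1. Acid (HCl, CH2Cl2, rt) should cyclise this with loss of dimethylamine to 5,6,7,8-tetramethoxy-4H-chromen-4-one F2. Enantioselective conjugate addition of 4-methoxyphenylboronic acid to F2 [Pd(OCOCF3)2, (R)-t-BuPyOx, NH4PF6, H2O, ClCH2CH2Cl, 60 °C] should then give 14, the pyridine-oxazoline ligand directing the aryl group to one face of the C2=C3 bond. The R ligand is expected to give 2S by the usual facial preference of this catalyst class; otherwise its antipode is used.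

2. Step 4. C-Trifluoroacetylation of the hindered enolate, which is twisted out of the ring plane, may be incomplete, and the 4-methoxybenzyl ether may be lost in the acidic work-up between the two stages. The fallback sets out from 9 and returns at 12. A haloform reaction of 9 (NaOCl, NaOH, dioxane–H2O, 60 °C) should pass through 2,2,2-trichloro-1-[3,4,5,6-tetramethoxy-2-[(4-methoxyphenyl)methoxy]phenyl]ethanone F3 (not isolated). Mild acidification should then give 3,4,5,6-tetramethoxy-2-[(4-methoxyphenyl)methoxy]benzoic acid F4. 1-Chloro-N,N,2-trimethylprop-1-en-1-amine (CH2Cl2, 0 °C) should convert F4 under neutral conditions into 3,4,5,6-tetramethoxy-2-[(4-methoxyphenyl)methoxy]benzoyl chloride F5. Acylation of diazomethane by F5 (CH2N2, Et3N, Et2O, 0 °C) should give 12.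

3. Step 2. The Lewis acid may cleave methyl ethers at 90 °C, and the reaction may stall at the aryl acetate because the only free ring position is flanked on both sides. The fallback sets out from 4 and returns at 7. Protection (MOMCl, i-Pr2NEt, CH2Cl2) should give 1,2,3,4-tetramethoxy-5-(methoxymethoxy)benzene F6. n-BuLi (THF, −78 to 0 °C) should remove the only ring hydrogen, which lies between OMOM and OMe, to give [2,3,4,5-tetramethoxy-6-(methoxymethoxy)phenyl]lithium F7. Acylation with N-methoxy-N-methylacetamide and aq NH4Cl quench should give 1-[2,3,4,5-tetramethoxy-6-(methoxymethoxy)phenyl]ethanone F8. HCl in MeOH (40 °C) should remove the acetal and return 7.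

**Further compounds**

F1 | step 5 | (E)-3-(dimethylamino)-1-(2-hydroxy-3,4,5,6-tetramethoxyphenyl)prop-2-en-1-one | CN(C)/C=C/C(=O)c1c(O)c(OC)c(OC)c(OC)c1OC
F2 | step 5 | 5,6,7,8-tetramethoxy-4H-chromen-4-one | O=c1ccoc2c(OC)c(OC)c(OC)c(OC)c12
F3 | step 4 | 2,2,2-trichloro-1-[3,4,5,6-tetramethoxy-2-[(4-methoxyphenyl)methoxy]phenyl]ethanone | COc1ccc(COc2c(OC)c(OC)c(OC)c(OC)c2C(=O)C(Cl)(Cl)Cl)cc1
F4 | step 4 | 3,4,5,6-tetramethoxy-2-[(4-methoxyphenyl)methoxy]benzoic acid | COc1ccc(COc2c(OC)c(OC)c(OC)c(OC)c2C(O)=O)cc1
F5 | step 4 | 3,4,5,6-tetramethoxy-2-[(4-methoxyphenyl)methoxy]benzoyl chloride | COc1ccc(COc2c(OC)c(OC)c(OC)c(OC)c2C(Cl)=O)cc1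
F6 | step 2 | 1,2,3,4-tetramethoxy-5-(methoxymethoxy)benzene | COCOc1cc(OC)c(OC)c(OC)c1OC
F7 | step 2 | [2,3,4,5-tetramethoxy-6-(methoxymethoxy)phenyl]lithium | COCOc1c([Li])c(OC)c(OC)c(OC)c1OC
F8 | step 2 | 1-[2,3,4,5-tetramethoxy-6-(methoxymethoxy)phenyl]ethanone | COCOc1c(C(C)=O)c(OC)c(OC)c(OC)c1OC
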